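**Plan**

- Retrosynthesis: the three methyl ethers are removed last. The coumarin pyranone is opened at O1–C2 and C3=C4 (Wittig olefination and lactonisation of a salicylaldehyde). The coumarin benzo ring is then cut at C4a–C8a and C5–C6 ([4+2]) into a flavon-6-yl bis(silyloxy)diene and an acyl-alkyne.
- Enabling feature: coumarin C7(OH)–C8(aryl)–C8a(O) is a 1,3-dioxygenated, 2-substituted benzene, which is the imprint of an α-aryl acetoacetate. C4a, next to C8a, carries the single carbon (C4) that the acyl group of the alkyne supplies.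
- The diene goes back through C-acetylation and oxidative cleavage to a 6-allylflavone, and that to the 5-O-allyl ether of apigenin 7,4'-dimethyl ether (Claisen rearrangement).
- Forward: flavone rings A, B and C come intact from apigenin. The coumarin benzo ring arises in the Diels–Alder benzannulation (step 10) and the coumarin pyranone ring in the Wittig–lactonisation (step 12).
- The dienophile is an S-ethyl thioester rather than an oxo-ester, so that the acyl group can be taken to the aldehyde with Pd and a silane. A hydride reagent would also attack the flavone pyranone.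
- Stereochemistry: the target has no stereocentre, so nothing has to be set.

Key step: step 10

Assumption: the target SMILES carries no stereodescriptor, so the hindered C8–C6 biaryl axis is left unassigned and no control of axial configuration is attempted.

Abbreviation used in names: Fl = 5,7-dimethoxy-2-(4-methoxyphenyl)-4-oxochromen-6-yl. The geometry drawn for enol ether 13 and ketene acetal 14 is of no consequence, because both carbons become aromatic.

**Route**

Step 1
Reactants: 1 apigenin
Product: 2 5-hydroxy-7-methoxy-2-(4-methoxyphenyl)chromen-4-one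
Conditions: Me2SO4 (2.2 equiv), K2CO3, acetone, reflux
Reagents that add atoms: dimethyl sulfate, COS(=O)(=O)OC
Why: Williamson O-methylation; the 7- and 4'-hydroxyls are free and acidic, whereas the 5-hydroxyl is tied up in a hydrogen bond to the C4 carbonyl and reacts last, so two equivalents should stop at the dimethyl ether.

Step 2
Reactants: 2 5-hydroxy-7-methoxy-2-(4-methoxyphenyl)chromen-4-one, 3 allyl bromide
Product: 4 7-methoxy-2-(4-methoxyphenyl)-5-(prop-2-enyloxy)chromen-4-one
Conditions: K2CO3, DMF, 60 °C
Reagents that add atoms: none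
Why: Williamson etherification; a polar aprotic solvent and a reactive allylic halide should alkylate the chelated 5-hydroxyl, the only phenol left.

Step 3
Reactants: 4 7-methoxy-2-(4-methoxyphenyl)-5-(prop-2-enyloxy)chromen-4-one
Product: 6 5-hydroxy-7-methoxy-2-(4-methoxyphenyl)-6-(prop-2-enyl)chromen-4-one, via ortho-dienone 5 (not isolated)
Conditions: PhNEt2, 200 °C, Ar
Reagents that add atoms: none
Why: aromatic Claisen rearrangement ([3,3]-sigmatropic shift); C6 is the only free position ortho to the 5-oxygen (the other is the ring-fusion carbon C4a), and dienone 5 re-aromatises by enolisation to the chelated phenol.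

Step 4
Reactants: 6 5-hydroxy-7-methoxy-2-(4-methoxyphenyl)-6-(prop-2-enyl)chromen-4-one
Product: 7 5,7-dimethoxy-2-(4-methoxyphenyl)-6-(prop-2-enyl)chromen-4-one
Conditions: Me2SO4 (excess), K2CO3, acetone, reflux
Reagents that add atoms: dimethyl sulfate, COS(=O)(=O)OC
Why: Williamson O-methylation under forcing conditions; capping the 5-hydroxyl keeps it from lactonising onto the later acetic ester and from consuming base and silylating agent.

Step 5
Reactants: 7 5,7-dimethoxy-2-(4-methoxyphenyl)-6-(prop-2-enyl)chromen-4-one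
Product: 9 2-Fl-acetic acid, via arylacetaldehyde 8 (not isolated)
Conditions: OsO4 (1 mol %), KHSO5 (as Oxone, 4 equiv), DMF, rt
Reagents that add atoms: potassium peroxymonosulfate, [K+].[O-]S(=O)(=O)OO
Why: OsO4-catalysed oxidative cleavage with peroxymonosulfate; the monosubstituted alkene forms the osmate far faster than the electron-poor, trisubstituted C2=C3 of the pyranone, and aldehyde 8 is oxidised on to the acid in the same flask.

Step 6
Reactants: 9 2-Fl-acetic acid
Product: 10 methyl 2-Fl-acetate
Conditions: MeOH, H2SO4 (cat.), reflux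
Reagents that add atoms: methanol, CO
Why: Fischer esterification of an unhindered arylacetic acid; the flavone and the aryl ethers are stable to acidic methanol.

Step 7
Reactants: 10 methyl 2-Fl-acetate, 11 1-acetylimidazole
Product: 12 methyl 2-Fl-3-oxobutanoate
Conditions: LiN(SiMe3)2 (2.2 equiv), THF, −78 °C; then 11, −78 → 0 °C; aq NH4Cl
Reagents that add atoms: none
Why: Claisen-type C-acylation of the lithium ester enolate by an acyl imidazole; the second equivalent of base takes up the more acidic β-keto ester as it forms, and the flavone offers no enolisable position.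

Step 8
Reactants: 12 methyl 2-Fl-3-oxobutanoate
Product: 14 (1Z)-2-Fl-1-methoxy-1,3-bis(trimethylsilyloxy)buta-1,3-diene, via mono-silyl enol ether 13 (not isolated)
Conditions: Me3SiOTf (2.4 equiv), Et3N (3 equiv), CH2Cl2, 0 °C → rt; crude, under Ar
Reagents that add atoms: trimethylsilyl trifluoromethanesulfonate, C[Si](C)(C)OS(=O)(=O)C(F)(F)F
Why: soft enolisation with silyl triflate and amine; the enol is silylated first to 13, then silylation of the ester carbonyl and loss of a proton from the terminal methyl should give the cross-conjugated diene, a double silylation known for β-keto esters.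

Step 9
Reactants: 15 propiolic acid
Product: 16 S-ethyl prop-2-ynethioate
Conditions: EtSH, DCC, CH2Cl2, −20 → 0 °C
Reagents that add atoms: ethanethiol, CCS
Why: carbodiimide (Steglich-type) thioesterification; run cold and without amine base, the thiol should acylate through the O-acylisourea rather than add to the triple bond.

Step 10
Reactants: 14 (1Z)-2-Fl-1-methoxy-1,3-bis(trimethylsilyloxy)buta-1,3-diene, 16 S-ethyl prop-2-ynethioate
Product: 19 S-ethyl 3-Fl-2,4-dihydroxybenzothioate, via cyclohexadiene cycloadduct 17 (not isolated), via bis(trimethylsilyl) ether 18 (not isolated)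
Conditions: 16 (1.5 equiv), PhMe, 80 °C; then 1 M HCl, THF, rt
Reagents that add atoms: none
Why: The oxygen donors at C1 and C3 of diene 14 raise its HOMO and put the largest coefficient on the terminal CH2, so it adds to the electron-poor alkyne 16 in a normal-demand, strongly asynchronous [4+2] cycloaddition; the CH2 terminus bonds to the thioester β-carbon (future C5–C6) and the ketene-acetal carbon to the α-carbon (future C4a–C8a), giving 1,4-cyclohexadiene 17. Loss of methanol from the mixed silyl ketal aromatises 17 to bis(silyl ether) 18, and dilute acid frees the two phenols of 19. The closest known reaction type is the Diels–Alder benzannulation of 1-methoxy-1,3-bis(trimethylsilyloxy)buta-1,3-dienes with acetylenic esters to 2,4-dihydroxybenzoates. The one six-membered carbocycle is closed by this intermolecular suprafacial [4π+2π] addition, both ring bonds being made in the same event. No stereocentre is created, since the sp3 ketal carbon of 17 is erased on aromatisation. The step needs regioselectivity (acyl group ortho to the ketal-derived oxygen), which the matched polarisation of diene and dienophile secures, while the flavonyl group on the internal diene carbon lies away from both bond-forming termini and favours the s-cis conformer.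

Step 11
Reactants: 19 S-ethyl 3-Fl-2,4-dihydroxybenzothioate
Product: 20 3-Fl-2,4-dihydroxybenzaldehyde
Conditions: Et3SiH (3 equiv), 10% Pd/C, acetone, rt
Reagents that add atoms: none
Why: Fukuyama reduction; zerovalent palladium inserts into the acyl–sulfur bond, the silane delivers hydride and reductive elimination releases the aldehyde, under neutral, non-hydridic conditions that leave the pyranone carbonyl and aryl ethers alone.

Step 12
Reactants: 20 3-Fl-2,4-dihydroxybenzaldehyde, 21 ethyl (triphenylphosphoranylidene)acetate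
Product: 23 8-Fl-7-hydroxychromen-2-one, via E-cinnamate 22 (not isolated)
Conditions: PhNEt2, reflux (215 °C), Ar
Reagents that add atoms: none
Why: Wittig olefination with a stabilised ylide gives cinnamate 22, which at this temperature isomerises and lactonises onto the ortho phenol with loss of ethanol, the classical coumarin synthesis from 2,4-dihydroxybenzaldehydes.

Step 13
Reactants: 23 8-Fl-7-hydroxychromen-2-one
Product: 24 8-[5,7-dihydroxy-2-(4-hydroxyphenyl)-4-oxochromen-6-yl]-7-hydroxychromen-2-one
Conditions: BBr3 (10 equiv), CH2Cl2, −78 °C → rt; then MeOH, H2O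
Reagents that add atoms: none
Why: Lewis-acid cleavage of aryl methyl ethers with BBr3; each ether goes through the aryloxyborane to the phenol, the 5-methoxy group fastest through chelation to the C4 carbonyl, and the coumarin lactone and the pyranone persist.

**Compound list**

1 | apigenin, 5,7-dihydroxy-2-(4-hydroxyphenyl)chromen-4-one | O=c1cc(-c2ccc(O)cc2)oc2cc(O)cc(O)c12 | starting material
2 | 5-hydroxy-7-methoxy-2-(4-methoxyphenyl)chromen-4-one | COc1ccc(-c2cc(=O)c3c(O)cc(OC)cc3o2)cc1 | intermediate
3 | allyl bromide | C=CCBr | starting material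
4 | 7-methoxy-2-(4-methoxyphenyl)-5-(prop-2-enyloxy)chromen-4-one | C=CCOc1cc(OC)cc2oc(-c3ccc(OC)cc3)cc(=O)c12 | intermediate
5 | 7-methoxy-2-(4-methoxyphenyl)-6-(prop-2-enyl)-6H-chromene-4,5-dione (ortho-dienone, racemic) | C=CCC1C(=O)C2=C(C=C1OC)OC(-c1ccc(OC)cc1)=CC2=O | intermediate (not isolated)
6 | 5-hydroxy-7-methoxy-2-(4-methoxyphenyl)-6-(prop-2-enyl)chromen-4-one | C=CCc1c(OC)cc2oc(-c3ccc(OC)cc3)cc(=O)c2c1O | intermediate
7 | 5,7-dimethoxy-2-(4-methoxyphenyl)-6-(prop-2-enyl)chromen-4-one | C=CCc1c(OC)cc2oc(-c3ccc(OC)cc3)cc(=O)c2c1OC | intermediate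
8 | 2-Fl-acetaldehyde | O=CCc1c(OC)cc2oc(-c3ccc(OC)cc3)cc(=O)c2c1OC | intermediate (not isolated)
9 | 2-Fl-acetic acid | OC(=O)Cc1c(OC)cc2oc(-c3ccc(OC)cc3)cc(=O)c2c1OC | intermediate
10 | methyl 2-Fl-acetate | COC(=O)Cc1c(OC)cc2oc(-c3ccc(OC)cc3)cc(=O)c2c1OC | intermediate
11 | 1-acetylimidazole | CC(=O)n1ccnc1 | starting material
12 | methyl 2-Fl-3-oxobutanoate (racemic, enolisable) | COC(=O)C(C(C)=O)c1c(OC)cc2oc(-c3ccc(OC)cc3)cc(=O)c2c1OC | intermediate
13 | methyl (Z)-2-Fl-3-(trimethylsilyloxy)but-2-enoate | COC(=O)/C(c1c(OC)cc2oc(-c3ccc(OC)cc3)cc(=O)c2c1OC)=C(/C)O[Si](C)(C)C | intermediate (not isolated)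
14 | (1Z)-2-Fl-1-methoxy-1,3-bis(trimethylsilyloxy)buta-1,3-diene | C=C(O[Si](C)(C)C)/C(c1c(OC)cc2oc(-c3ccc(OC)cc3)cc(=O)c2c1OC)=C(/OC)O[Si](C)(C)C | intermediate
15 | propiolic acid | C#CC(=O)O | starting material
16 | S-ethyl prop-2-ynethioate | C#CC(=O)SCC | intermediate
17 | S-ethyl 5-Fl-6-methoxy-4,6-bis(trimethylsilyloxy)cyclohexa-1,4-diene-1-carbothioate (racemic) | CCSC(=O)C1=CCC(O[Si](C)(C)C)=C(c2c(OC)cc3oc(-c4ccc(OC)cc4)cc(=O)c3c2OC)C1(OC)O[Si](C)(C)C | intermediate (not isolated)
18 | S-ethyl 3-Fl-2,4-bis(trimethylsilyloxy)benzothioate | CCSC(=O)c1ccc(O[Si](C)(C)C)c(-c2c(OC)cc3oc(-c4ccc(OC)cc4)cc(=O)c3c2OC)c1O[Si](C)(C)C | intermediate (not isolated)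
19 | S-ethyl 3-Fl-2,4-dihydroxybenzothioate | CCSC(=O)c1ccc(O)c(-c2c(OC)cc3oc(-c4ccc(OC)cc4)cc(=O)c3c2OC)c1O | intermediate
20 | 3-Fl-2,4-dihydroxybenzaldehyde | O=Cc1ccc(O)c(-c2c(OC)cc3oc(-c4ccc(OC)cc4)cc(=O)c3c2OC)c1O | intermediate
21 | ethyl (triphenylphosphoranylidene)acetate | CCOC(=O)C=P(c1ccccc1)(c1ccccc1)c1ccccc1 | starting material
22 | ethyl (E)-3-(3-Fl-2,4-dihydroxyphenyl)prop-2-enoate | CCOC(=O)/C=C/c1ccc(O)c(-c2c(OC)cc3oc(-c4ccc(OC)cc4)cc(=O)c3c2OC)c1O | intermediate (not isolated)
23 | 8-Fl-7-hydroxychromen-2-one | O=c1ccc2ccc(O)c(-c3c(OC)cc4oc(-c5ccc(OC)cc5)cc(=O)c4c3OC)c2o1 | intermediate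
24 | 8-[5,7-dihydroxy-2-(4-hydroxyphenyl)-4-oxochromen-6-yl]-7-hydroxychromen-2-one | O=c1ccc2ccc(O)c(-c3c(O)cc4oc(-c5ccc(O)cc5)cc(=O)c4c3O)c2o1 | target

**Step count**

Total: 13 steps. Longest linear sequence: 12 steps (steps 1–8 and 10–13); step 9 is a one-step side branch.

**Steps most likely to fail**

Step 10. The hindered, moisture-sensitive diene may be lost to protodesilylation, or to open-chain Mukaiyama–Michael addition that does not close the ring, before cycloaddition takes place. The fallback gives up the benzannulation: the biaryl bond is made by cross-coupling and the coumarin ring by a Pechmann-type annulation. It sets out from 2 and comes back to the route at 24.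
- Regioselective iodination of 2 at C6 (BnMe3N+ ICl2−, CaCO3, CH2Cl2–MeOH, rt) should give 5-hydroxy-6-iodo-7-methoxy-2-(4-methoxyphenyl)chromen-4-one F1.
- O-Methylation (Me2SO4, K2CO3, acetone, reflux) gives 6-iodo-5,7-dimethoxy-2-(4-methoxyphenyl)chromen-4-one F2.
- Suzuki–Miyaura coupling of F2 with commercial 2,6-dimethoxyphenylboronic acid (Pd(OAc)2, 2-dicyclohexylphosphino-2',6'-dimethoxybiphenyl, K3PO4, PhMe–H2O, 100 °C) gives 6-(2,6-dimethoxyphenyl)-5,7-dimethoxy-2-(4-methoxyphenyl)chromen-4-one F3.
- BBr3 in CH2Cl2 removes all five methyl groups to give 6-(2,6-dihydroxyphenyl)-5,7-dihydroxy-2-(4-hydroxyphenyl)chromen-4-one F4.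
- Hydroarylation–lactonisation of the free resorcinol ring of F4 with propiolic acid 15 (Pd(OAc)2 cat., CF3CO2H, CH2Cl2, rt) should give 24. The two open positions of that ring are equivalent, and it is the most electron-rich ring of F4.

Step 8. The silyl triflate may activate the Lewis-basic pyranone carbonyl towards attack by the ketene acetal of a second molecule, or the second silylation may stall at 13. The fallback replaces the one-pot electrophilic silylation by an isolable enol ether and a kinetic lithium dienolate. It sets out from 12 and comes back at 19.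
- Silylation of 12 with tBuMe2SiCl and imidazole in DMF gives the chromatographable methyl (Z)-3-(tert-butyldimethylsilyloxy)-2-Fl-but-2-enoate F5.
- Deprotonation of the terminal methyl with LiN(iPr)2 (1.05 equiv, THF, −78 °C) and trapping with Me3SiCl gives (1Z)-3-(tert-butyldimethylsilyloxy)-2-Fl-1-methoxy-1-(trimethylsilyloxy)buta-1,3-diene F6. The methyl protons are far more acidic than the flavone C3–H, so one equivalent of base should suffice.
- F6 is heated with 16 as in step 10 and worked up with Bu4NF–AcOH to strip both silyl groups, giving 19.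

Step 11. Dehydrogenative silylation of the two free phenols may release hydrogen at the palladium surface, leading to over-reduction of the aldehyde or saturation of the flavone C2=C3 bond, and sulfur may deactivate the catalyst. The fallback masks the phenols before the reduction. It sets out from 19 and comes back at 20.
- Acetylation (Ac2O, pyridine, 4-dimethylaminopyridine cat.) gives S-ethyl 2,4-diacetoxy-3-Fl-benzothioate F7.
- Fukuyama reduction (Et3SiH, Pd/C, acetone) gives 2,4-diacetoxy-3-Fl-benzaldehyde F8.
- Methanolysis (K2CO3, MeOH, rt) returns 20.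

**Further compounds**

F1 | step 10 | 5-hydroxy-6-iodo-7-methoxy-2-(4-methoxyphenyl)chromen-4-one | COc1ccc(-c2cc(=O)c3c(O)c(I)c(OC)cc3o2)cc1
F2 | step 10 | 6-iodo-5,7-dimethoxy-2-(4-methoxyphenyl)chromen-4-one | COc1ccc(-c2cc(=O)c3c(OC)c(I)c(OC)cc3o2)cc1
F3 | step 10 | 6-(2,6-dimethoxyphenyl)-5,7-dimethoxy-2-(4-methoxyphenyl)chromen-4-one | COc1ccc(-c2cc(=O)c3c(OC)c(-c4c(OC)cccc4OC)c(OC)cc3o2)cc1
F4 | step 10 | 6-(2,6-dihydroxyphenyl)-5,7-dihydroxy-2-(4-hydroxyphenyl)chromen-4-one | O=c1cc(-c2ccc(O)cc2)oc2cc(O)c(-c3c(O)cccc3O)c(O)c12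
F5 | step 8 | methyl (Z)-3-(tert-butyldimethylsilyloxy)-2-Fl-but-2-enoate | COC(=O)/C(c1c(OC)cc2oc(-c3ccc(OC)cc3)cc(=O)c2c1OC)=C(/C)O[Si](C)(C)C(C)(C)C
F6 | step 8 | (1Z)-3-(tert-butyldimethylsilyloxy)-2-Fl-1-methoxy-1-(trimethylsilyloxy)buta-1,3-diene | C=C(O[Si](C)(C)C(C)(C)C)/C(c1c(OC)cc2oc(-c3ccc(OC)cc3)cc(=O)c2c1OC)=C(/OC)O[Si](C)(C)C
F7 | step 11 | S-ethyl 2,4-diacetoxy-3-Fl-benzothioate | CCSC(=O)c1ccc(OC(C)=O)c(-c2c(OC)cc3oc(-c4ccc(OC)cc4)cc(=O)c3c2OC)c1OC(C)=O
F8 | step 11 | 2,4-diacetoxy-3-Fl-benzaldehyde | O=Cc1ccc(OC(C)=O)c(-c2c(OC)cc3oc(-c4ccc(OC)cc4)cc(=O)c3c2OC)c1OC(C)=O
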